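Ring C is dissected across its β-aryloxy ketone. The key step exploits the ortho placement of C4 and O1 on ring A and the 1,3-relationship of the C4 carbonyl to the O1–C2 ether: in one flask a salicylaldehyde (ring A, carrying the (S)-N-sulfinylpiperidine at the future C6 and one free phenol, the future O1) and a tert-butyl arylpropiolate (C2, C3, ring B) are joined by rhodium-catalysed hydroacylation (C3–C4) and a thiourea-catalysed oxa-Michael closure (O1–C2) that sets C2. The temporary C3 ester directs both events and is later lost as CO2; the piperidine centre comes from N-tert-butanesulfinyl imine chemistry.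

Key step: step 7

Remark: flavanone numbering (O1, C2, C3, C4, C4a, C5 to C8, C8a; ring B on C2) is used throughout. C3 of 16 and 17 is an epimerisable, partly enolised centre; it is left unassigned and disappears in step 8.
Assumption: compounds 1, 3, 4 and 12 are taken as catalogue chemicals.

Step 1
Reactants: 1 3,5-bis(benzyloxy)phenol
Product: 2 [3,5-bis(benzyloxy)phenoxy]triisopropylsilane
Conditions: TIPSCl, imidazole, DMF, rt
Reagents that add atoms: chlorotri(propan-2-yl)silane (TIPSCl), CC(C)[Si](Cl)(C(C)C)C(C)C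
Why: Silyl ether formation on the only free hydroxyl; the bulky, poorly coordinating TIPS ether shields its two flanking positions, so the later lithiation can only go between the two benzyloxy groups.

Step 2
Reactants: 3 5-chloropentanal; 4 (S)-2-methylpropane-2-sulfinamide
Product: 5 (S,E)-N-(5-chloropentylidene)-2-methylpropane-2-sulfinamide
Conditions: CuSO4, CH2Cl2, rt
Reagents that add atoms: none
Why: Condensation of an aldehyde with tert-butanesulfinamide under CuSO4 dehydration (sulfinimine formation) should give the E-aldimine and leave the primary chloride untouched.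

Step 3
Reactants: 2 [3,5-bis(benzyloxy)phenoxy]triisopropylsilane; 5 (S,E)-N-(5-chloropentylidene)-2-methylpropane-2-sulfinamide
Product: 9 (2S)-2-[2,6-bis(benzyloxy)-4-(triisopropylsilyloxy)phenyl]-1-[(S)-tert-butylsulfinyl]piperidine, via aryllithium 6 (not isolated), via arylmagnesium bromide 7 (not isolated), via open-chain sulfinamide 8 (not isolated)
Conditions: n-BuLi, THF, 0 °C; MgBr2·OEt2, 0 °C; then 5, toluene, −78 to −20 °C; then KN(SiMe3)2, 0 °C to rt
Reagents that add atoms: none
Why: Directed ortho-metalation between the two benzyloxy groups, Li-to-Mg exchange and addition of the aryl Grignard reagent to the N-sulfinyl aldimine through the six-membered Mg–O=S chelated chair transition state should give the (S) carbon from the (S)-sulfinyl group (minor diastereomer removed by chromatography), after which the potassium sulfinamide closes the piperidine by 6-exo-tet N-alkylation.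

Step 4
Reactants: 9 (2S)-2-[2,6-bis(benzyloxy)-4-(triisopropylsilyloxy)phenyl]-1-[(S)-tert-butylsulfinyl]piperidine
Product: 10 3,5-bis(benzyloxy)-4-{(2S)-1-[(S)-tert-butylsulfinyl]piperidin-2-yl}phenol
Conditions: Bu4NF, THF, 0 °C
Reagents that add atoms: none
Why: Fluoride cleavage of the aryl silyl ether frees the phenol para to the piperidine, while the sulfinamide and the benzyl ethers are inert to fluoride.

Step 5
Reactants: 10 3,5-bis(benzyloxy)-4-{(2S)-1-[(S)-tert-butylsulfinyl]piperidin-2-yl}phenol
Product: 11 2,4-bis(benzyloxy)-6-hydroxy-3-{(2S)-1-[(S)-tert-butylsulfinyl]piperidin-2-yl}benzaldehyde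
Conditions: MgCl2, Et3N, paraformaldehyde, MeCN, reflux
Reagents that add atoms: paraformaldehyde (as formaldehyde), C=O
Why: Magnesium-phenoxide-directed ortho-formylation (Casnati–Skattebøl reaction) puts CHO only ortho to the free OH, and because both ortho positions are equivalent a single salicylaldehyde should result whose free OH is the future O1.

Step 6
Reactants: 12 1-(benzyloxy)-4-ethynylbenzene
Product: 14 tert-butyl 3-[4-(benzyloxy)phenyl]prop-2-ynoate, via lithium acetylide 13 (not isolated)
Conditions: n-BuLi, THF, −78 °C; then Boc2O, −78 °C to rt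
Reagents that add atoms: di-tert-butyl dicarbonate (Boc2O), CC(C)(C)OC(=O)OC(=O)OC(C)(C)C
Why: C-acylation of a lithium acetylide with Boc2O is a standard route to tert-butyl alkynoates.

Step 7
Reactants: 11 2,4-bis(benzyloxy)-6-hydroxy-3-{(2S)-1-[(S)-tert-butylsulfinyl]piperidin-2-yl}benzaldehyde; 14 tert-butyl 3-[4-(benzyloxy)phenyl]prop-2-ynoate
Product: 16 tert-butyl (2S)-5,7-bis(benzyloxy)-2-[4-(benzyloxy)phenyl]-6-{(2S)-1-[(S)-tert-butylsulfinyl]piperidin-2-yl}-4-oxochromane-3-carboxylate, via alkylidene β-ketoester 15 (not isolated)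
Conditions: [Rh(cod)OMe]2 (2.5 mol %), dppf (5 mol %), toluene, 60 °C; then −25 °C, 9-epi-aminocinchona 3,5-bis(trifluoromethyl)phenyl thiourea (10 mol %; pseudoenantiomer giving 2S)
Reagents that add atoms: none
Why: Proposed new method: the rhodium phenoxide of 11 should add the aldehyde C–H bond to monovalent rhodium to give a chelated trivalent acyl hydride, which hydrometalates the ynoate with hydride going to the aryl-bearing carbon and then forms C3–C4 by reductive elimination to give 15; the closest known reaction is the rhodium-catalysed hydroacylation of internal aryl alkynes by salicylaldehydes with ensuing oxo-Michael closure to chroman-4-ones, which has not been shown for arylpropiolates or joined to a chiral closure. At −25 °C the bifunctional thiourea should bind the β-ketoester by two hydrogen bonds while its quinuclidine guides the phenol, so that ring C closes by a 6-endo-trig oxa-Michael addition, the mode known for thiourea-catalysed cyclisation of 2-hydroxyaryl alkylidene β-ketoesters. C2 is set by the catalyst (the quinine- or quinidine-derived pseudoenantiomer is chosen for 2S), independently of the remote piperidine centre, and C3 is epimerisable and of no consequence. The regioselectivity of C–C formation rests on the polarisation of the ynoate and on the known preference for acyl transfer to the alkyne carbon remote from the aryl group. Only one oxygen can close because the two phenols flanking the piperidine are benzylated, which fixes the piperidine at C6 and not C8, and the non-basic sulfinamide nitrogen leaves no internal base for an uncontrolled closure.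

Step 8
Reactants: 16 tert-butyl (2S)-5,7-bis(benzyloxy)-2-[4-(benzyloxy)phenyl]-6-{(2S)-1-[(S)-tert-butylsulfinyl]piperidin-2-yl}-4-oxochromane-3-carboxylate
Product: 18 (2S)-5,7-bis(benzyloxy)-2-[4-(benzyloxy)phenyl]-6-[(2S)-piperidin-2-yl]chroman-4-one, via β-keto acid 17 (not isolated)
Conditions: 4 M HCl in dioxane, rt then 50 °C; evaporate, triturate the hydrochloride with Et2O, then aq. NaHCO3
Reagents that add atoms: none
Why: Anhydrous HCl cleaves the N–S bond and the tert-butyl ester and the β-keto acid loses CO2 on warming (acidolysis and decarboxylation), and under acid the β-aryloxy ketone has no E1cB ring-opening path, so C2 should keep its configuration.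

Step 9
Reactants: 18 (2S)-5,7-bis(benzyloxy)-2-[4-(benzyloxy)phenyl]-6-[(2S)-piperidin-2-yl]chroman-4-one
Product: 19 (2S)-5,7-bis(benzyloxy)-2-[4-(benzyloxy)phenyl]-6-[(2S)-1-methylpiperidin-2-yl]chroman-4-one
Conditions: aq. HCHO, NaBH(OAc)3, ClCH2CH2Cl, rt
Reagents that add atoms: formaldehyde, C=O
Why: Reductive amination methylates the secondary amine; the hindered aryl ketone should not be reduced by NaBH(OAc)3, and the benzyl ethers keep ring A from Mannich attack by formaldehyde.

Step 10
Reactants: 19 (2S)-5,7-bis(benzyloxy)-2-[4-(benzyloxy)phenyl]-6-[(2S)-1-methylpiperidin-2-yl]chroman-4-one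
Product: 20 (2S)-5,7-dihydroxy-2-(4-hydroxyphenyl)-6-[(2S)-1-methylpiperidin-2-yl]chroman-4-one
Conditions: H2 (1 atm), 10% Pd/C, EtOAc/MeOH, rt
Reagents that add atoms: none
Why: Hydrogenolysis of the three benzyl ethers under neutral conditions avoids the base-induced ring opening that would scramble C2, and the conjugated, hydrogen-bonded ketone and the hindered benzylic C–N bond should survive.

Compound list
1 | 3,5-bis(benzyloxy)phenol | Oc1cc(OCc2ccccc2)cc(OCc2ccccc2)c1 | starting material
2 | [3,5-bis(benzyloxy)phenoxy]triisopropylsilane | CC(C)[Si](Oc1cc(OCc2ccccc2)cc(OCc2ccccc2)c1)(C(C)C)C(C)C | intermediate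
3 | 5-chloropentanal | O=CCCCCCl | starting material
4 | (S)-2-methylpropane-2-sulfinamide | CC(C)(C)[S@](=O)N | starting material
5 | (S,E)-N-(5-chloropentylidene)-2-methylpropane-2-sulfinamide | CC(C)(C)[S@](=O)/N=C/CCCCCl | intermediate
6 | [2,6-bis(benzyloxy)-4-(triisopropylsilyloxy)phenyl]lithium | [Li]c1c(OCc2ccccc2)cc(O[Si](C(C)C)(C(C)C)C(C)C)cc1OCc1ccccc1 | intermediate (not isolated)
7 | [2,6-bis(benzyloxy)-4-(triisopropylsilyloxy)phenyl]magnesium bromide | Br[Mg]c1c(OCc2ccccc2)cc(O[Si](C(C)C)(C(C)C)C(C)C)cc1OCc1ccccc1 | intermediate (not isolated)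
8 | (S)-N-{(1S)-1-[2,6-bis(benzyloxy)-4-(triisopropylsilyloxy)phenyl]-5-chloropentyl}-2-methylpropane-2-sulfinamide (present in the flask as its N-magnesium salt) | CC(C)(C)[S@](=O)N[C@@H](CCCCCl)c1c(OCc2ccccc2)cc(O[Si](C(C)C)(C(C)C)C(C)C)cc1OCc1ccccc1 | intermediate (not isolated)
9 | (2S)-2-[2,6-bis(benzyloxy)-4-(triisopropylsilyloxy)phenyl]-1-[(S)-tert-butylsulfinyl]piperidine | CC(C)(C)[S@](=O)N1CCCC[C@H]1c1c(OCc2ccccc2)cc(O[Si](C(C)C)(C(C)C)C(C)C)cc1OCc1ccccc1 | intermediate
10 | 3,5-bis(benzyloxy)-4-{(2S)-1-[(S)-tert-butylsulfinyl]piperidin-2-yl}phenol | CC(C)(C)[S@](=O)N1CCCC[C@H]1c1c(OCc2ccccc2)cc(O)cc1OCc1ccccc1 | intermediate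
11 | 2,4-bis(benzyloxy)-6-hydroxy-3-{(2S)-1-[(S)-tert-butylsulfinyl]piperidin-2-yl}benzaldehyde | CC(C)(C)[S@](=O)N1CCCC[C@H]1c1c(OCc2ccccc2)cc(O)c(C=O)c1OCc1ccccc1 | intermediate
12 | 1-(benzyloxy)-4-ethynylbenzene | C#Cc1ccc(OCc2ccccc2)cc1 | starting material
13 | lithium [4-(benzyloxy)phenyl]acetylide | [Li]C#Cc1ccc(OCc2ccccc2)cc1 | intermediate (not isolated)
14 | tert-butyl 3-[4-(benzyloxy)phenyl]prop-2-ynoate | CC(C)(C)OC(=O)C#Cc1ccc(OCc2ccccc2)cc1 | intermediate
15 | tert-butyl (2Z)-2-(2,4-bis(benzyloxy)-6-hydroxy-3-{(2S)-1-[(S)-tert-butylsulfinyl]piperidin-2-yl}benzoyl)-3-[4-(benzyloxy)phenyl]prop-2-enoate | CC(C)(C)[S@](=O)N1CCCC[C@H]1c1c(OCc2ccccc2)cc(O)c(c1OCc1ccccc1)C(=O)/C(C(=O)OC(C)(C)C)=C/c1ccc(OCc2ccccc2)cc1 | intermediate (not isolated)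
16 | tert-butyl (2S)-5,7-bis(benzyloxy)-2-[4-(benzyloxy)phenyl]-6-{(2S)-1-[(S)-tert-butylsulfinyl]piperidin-2-yl}-4-oxochromane-3-carboxylate (C3 unassigned) | CC(C)(C)[S@](=O)N1CCCC[C@H]1c1c(OCc2ccccc2)cc2c(c1OCc1ccccc1)C(=O)C(C(=O)OC(C)(C)C)[C@@H](c1ccc(OCc3ccccc3)cc1)O2 | intermediate
17 | (2S)-5,7-bis(benzyloxy)-2-[4-(benzyloxy)phenyl]-4-oxo-6-[(2S)-piperidin-2-yl]chromane-3-carboxylic acid (C3 unassigned; hydrochloride in the flask) | N1CCCC[C@H]1c1c(OCc2ccccc2)cc2c(c1OCc1ccccc1)C(=O)C(C(=O)O)[C@@H](c1ccc(OCc3ccccc3)cc1)O2 | intermediate (not isolated)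
18 | (2S)-5,7-bis(benzyloxy)-2-[4-(benzyloxy)phenyl]-6-[(2S)-piperidin-2-yl]chroman-4-one | N1CCCC[C@H]1c1c(OCc2ccccc2)cc2c(c1OCc1ccccc1)C(=O)C[C@@H](c1ccc(OCc3ccccc3)cc1)O2 | intermediate
19 | (2S)-5,7-bis(benzyloxy)-2-[4-(benzyloxy)phenyl]-6-[(2S)-1-methylpiperidin-2-yl]chroman-4-one | CN1CCCC[C@H]1c1c(OCc2ccccc2)cc2c(c1OCc1ccccc1)C(=O)C[C@@H](c1ccc(OCc3ccccc3)cc1)O2 | intermediate
20 | (2S)-5,7-dihydroxy-2-(4-hydroxyphenyl)-6-[(2S)-1-methylpiperidin-2-yl]chroman-4-one | CN1CCCC[C@H]1c1c(O)cc2c(c1O)C(=O)C[C@@H](c1ccc(O)cc1)O2 | target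

Total step count: 10. Longest linear sequence: 8 steps (steps 1, 3, 4, 5, 7, 8, 9, 10).

Steps most likely to fail

Step 7 (bears the label). The acyl rhodium species may lose CO before it meets the alkyne, hydride may be delivered to the wrong alkyne carbon, or the ring may close without the chiral catalyst during the warm hydroacylation stage, which would cost facial control at C2. The fallback uses known chemistry, sets out from 11 and returns to the route at 16. Addition of the lithium enolate of tert-butyl acetate (LiN(iPr)2, THF, −78 °C, excess) to the aldehyde should give the β-hydroxy ester F1 as a carbinol mixture. MnO2 in CH2Cl2 should oxidise the benzylic carbinol to the β-keto ester F2. Knoevenagel condensation of F2 with 4-(benzyloxy)benzaldehyde (piperidinium acetate, toluene, 4 Å sieves, rt) should give 15, this time isolated, which is closed with the same thiourea at −25 °C to 16. This fallback builds ring C by Knoevenagel condensation and oxa-Michael addition instead of hydroacylation.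

Step 3. The hindered, basic aryl Grignard reagent may deprotonate the enolisable aldimine instead of adding to it, or add with poor facial selectivity. The fallback sets out from 2 and returns at 18. After lithiation to 6 as before, acylation with 5-chloro-N-methoxy-N-methylpentanamide (Weinreb ketone synthesis) should give the aryl ketone F3. Condensation with tert-butanesulfinamide F5 (enantiomer giving the (1S) product F6; Ti(OEt)4, THF, reflux; expected to be slow for this hindered ketone) should give the N-sulfinyl ketimine F4. NaBH4 reduction (THF, −48 °C) through the cyclic transition state bound at the sulfinyl oxygen should give the open-chain sulfinamide F6, now isolated and purified, which KN(SiMe3)2 cyclises to F7 as in step 3. F7 is carried on like 9 through steps 4, 5, 7 and 8, the last of which removes the sulfinyl group.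

Step 10. Hydrogenolysis may also cut the benzylic C2–O1 bond or the benzylic C–N bond, or stall through amine poisoning of the catalyst. The fallback goes from 19 directly to 20 by Lewis-acid debenzylation with BCl3 and pentamethylbenzene as benzyl-cation scavenger (CH2Cl2, −78 °C); it makes no new compound.

Further compounds
F1 | step 7 | tert-butyl 3-(2,4-bis(benzyloxy)-6-hydroxy-3-{(2S)-1-[(S)-tert-butylsulfinyl]piperidin-2-yl}phenyl)-3-hydroxypropanoate (carbinol centre unassigned) | CC(C)(C)[S@](=O)N1CCCC[C@H]1c1c(OCc2ccccc2)cc(O)c(c1OCc1ccccc1)C(O)CC(=O)OC(C)(C)C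
F2 | step 7 | tert-butyl 3-(2,4-bis(benzyloxy)-6-hydroxy-3-{(2S)-1-[(S)-tert-butylsulfinyl]piperidin-2-yl}phenyl)-3-oxopropanoate | CC(C)(C)[S@](=O)N1CCCC[C@H]1c1c(OCc2ccccc2)cc(O)c(c1OCc1ccccc1)C(=O)CC(=O)OC(C)(C)C
F3 | step 3 | 1-[2,6-bis(benzyloxy)-4-(triisopropylsilyloxy)phenyl]-5-chloropentan-1-one | O=C(CCCCCl)c1c(OCc2ccccc2)cc(O[Si](C(C)C)(C(C)C)C(C)C)cc1OCc1ccccc1
F4 | step 3 | N-{1-[2,6-bis(benzyloxy)-4-(triisopropylsilyloxy)phenyl]-5-chloropentylidene}-2-methylpropane-2-sulfinamide (C=N geometry unassigned) | CC(C)(C)S(=O)N=C(CCCCCl)c1c(OCc2ccccc2)cc(O[Si](C(C)C)(C(C)C)C(C)C)cc1OCc1ccccc1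
F5 | step 3 | 2-methylpropane-2-sulfinamide (one enantiomer; sulfur drawn without its configuration in F4 to F7) | CC(C)(C)S(=O)N
F6 | step 3 | N-{(1S)-1-[2,6-bis(benzyloxy)-4-(triisopropylsilyloxy)phenyl]-5-chloropentyl}-2-methylpropane-2-sulfinamide | CC(C)(C)S(=O)N[C@@H](CCCCCl)c1c(OCc2ccccc2)cc(O[Si](C(C)C)(C(C)C)C(C)C)cc1OCc1ccccc1
F7 | step 3 | (2S)-2-[2,6-bis(benzyloxy)-4-(triisopropylsilyloxy)phenyl]-1-(tert-butylsulfinyl)piperidine | CC(C)(C)S(=O)N1CCCC[C@H]1c1c(OCc2ccccc2)cc(O[Si](C(C)C)(C(C)C)C(C)C)cc1OCc1ccccc1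
F0 | step 10 | none | none
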